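Retrosynthesis: the two ArO–CH2Ph bonds are cut first; the C3 CH2OH and the C4 aryl ketone are traced back to the carbonyl carbon and the ArCH–O carbon of a γ-lactone fused across C3–C4; then C2–C3 is cut (carbene C–H insertion), then the C3 diazo group, the O1–C2 ether bond (imidate alkylation), and last the lactone C–O bond and the C4–CHAr bond (succinate aldol).
Forward: the lactone ring is made first by aldol–lactonisation, the arylmethyl ether and the diazo group are attached, the oxolane then closes onto the lactone by C–H insertion to a cis-fused 3,7-dioxabicyclo[3.3.0]octan-8-one, and hydride finally opens the lactone ring.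
Enabling feature: in the oxolane (O1, C2 aryl, C3 CH2OH, C4 aroyl, C5 H2) the hydrogen on C2 is benzylic and α to O1, and C2 is the fifth atom from C3 along C3–C4–C5–O1–C2; C2–C3 can therefore come from a C3 carbene and a C–H bond of a plain arylmethyl ether, with the lactone carbonyl on C3 as latent CH2OH and the lactone ArCH–O on C4 as latent aryl ketone.
Stereochemistry: (R)-4-benzyloxazolidin-2-one sets C4 in an Evans syn aldol; cis fusion relays C4 to C3 and endo insertion relays it to C2, giving an all-cis oxolane in which C2 and C4 already have their final relationship; C3 is then inverted by base at the aldehyde oxidation level to the all-trans isomer, so the absolute configuration of the target rests on C2.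
Starting materials: commercial 3-(benzyloxy)-4-methoxybenzaldehyde (O-benzylisovanillin), (R)-4-benzyloxazolidin-2-one and methyl 4-chloro-4-oxobutanoate; benzyl ethers mask both phenols throughout.

Key step: step 9

Remark: the insertion is taken to deliver the new aryl group endo (cis to the lactone carbonyl carbon), as is known for dirhodium-catalysed insertions of this lactone class; for that reason C3, not C4, is the centre corrected after ring opening.

Step 1
Reactants: 1 3-(benzyloxy)-4-methoxybenzaldehyde
Product: 2 [3-(benzyloxy)-4-methoxyphenyl]methanol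
Conditions: NaBH4, MeOH, 0 °C
Reagents that add atoms: none
Why: Borohydride reduction of an aromatic aldehyde gives the benzylic alcohol, and nothing else in 1 is reducible under these conditions.

Step 2
Reactants: 2 [3-(benzyloxy)-4-methoxyphenyl]methanol
Product: 3 3-(benzyloxy)-4-methoxybenzyl 2,2,2-trichloroacetimidate
Conditions: Cl3CCN, DBU (10 mol %), CH2Cl2, 0 °C
Reagents that add atoms: trichloroacetonitrile, N#CC(Cl)(Cl)Cl
Why: DBU-catalysed addition of the alcohol to the electron-poor nitrile (trichloroacetimidate formation) turns the benzylic hydroxyl into a leaving group that acid alone can activate; 3 is used promptly because electron-rich benzyl imidates rearrange on storage.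

Step 3
Reactants: 4 (R)-4-benzyloxazolidin-2-one; 5 methyl 4-chloro-4-oxobutanoate
Product: 6 methyl 4-[(R)-4-benzyl-2-oxooxazolidin-3-yl]-4-oxobutanoate
Conditions: n-BuLi, THF, −78 °C; then 5, −78 → 0 °C
Reagents that add atoms: none
Why: N-Acylation of the lithiated oxazolidinone by the acid chloride is much faster than attack on the methyl ester, so the succinate half-ester is attached through its chloride end only.

Step 4
Reactants: 6 methyl 4-[(R)-4-benzyl-2-oxooxazolidin-3-yl]-4-oxobutanoate; 1 3-(benzyloxy)-4-methoxybenzaldehyde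
Product: 8 (R)-4-benzyl-3-{[(2R,3R)-2-[3-(benzyloxy)-4-methoxyphenyl]-5-oxooxolan-3-yl]carbonyl}oxazolidin-2-one (trans lactone), via syn-aldol hydroxy ester 7 (not isolated)
Conditions: Bu2BOTf, iPr2NEt, CH2Cl2, −78 → 0 °C; 1, −78 → 0 °C; MeOH, pH 7 buffer, H2O2, 0 °C; then PPTS (cat.), CH2Cl2, rt
Reagents that add atoms: none
Why: Evans syn aldol reaction followed by lactonisation: Bu2BOTf enolises the imide (not the ester) to the Z boron enolate, which adds to 1 through a Zimmerman–Traxler chair on the face turned away from the benzyl group of the (R)-auxiliary and so should set both new centres as (3R,4R) in 7; the γ-hydroxy ester then closes to the lactone, and the syn aldol relationship becomes the trans 2,3-relationship of 8.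

Step 5
Reactants: 8 (R)-4-benzyl-3-{[(2R,3R)-2-[3-(benzyloxy)-4-methoxyphenyl]-5-oxooxolan-3-yl]carbonyl}oxazolidin-2-one
Product: 10 (2R,3R)-2-[3-(benzyloxy)-4-methoxyphenyl]-5-oxooxolane-3-carboxylic acid (trans aryl paraconic acid), via peroxy acid 9 (not isolated)
Conditions: LiOH, H2O2, THF/H2O, 0 °C; Na2SO3; HCl to pH 2
Reagents that add atoms: hydrogen peroxide, OO
Why: Hydroperoxide hydrolysis of an N-acyl oxazolidinone: HOO− attacks the exocyclic imide carbonyl selectively, sulfite reduces the peroxy acid 9, and acidification recloses any lactone opened by base (only one γ-lactone is possible), with no stereocentre touched.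

Step 6
Reactants: 10 (2R,3R)-2-[3-(benzyloxy)-4-methoxyphenyl]-5-oxooxolane-3-carboxylic acid
Product: 11 (4S,5R)-5-[3-(benzyloxy)-4-methoxyphenyl]-4-(hydroxymethyl)oxolan-2-one
Conditions: BH3·SMe2, THF, 0 °C → rt; MeOH quench
Reagents that add atoms: none
Why: Chemoselective borane reduction: BH3 reduces the carboxylic acid through its acyloxyborane far faster than it reduces the lactone, and the neutral conditions avoid the alkoxide that would let the β-(hydroxymethyl) lactone translactonise.

Step 7
Reactants: 11 (4S,5R)-5-[3-(benzyloxy)-4-methoxyphenyl]-4-(hydroxymethyl)oxolan-2-one; 3 3-(benzyloxy)-4-methoxybenzyl 2,2,2-trichloroacetimidate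
Product: 12 (4S,5R)-5-[3-(benzyloxy)-4-methoxyphenyl]-4-({[3-(benzyloxy)-4-methoxyphenyl]methoxy}methyl)oxolan-2-one
Conditions: CSA (10 mol %), CH2Cl2, 0 °C → rt
Reagents that add atoms: none
Why: Acid-catalysed O-alkylation with a trichloroacetimidate: protonated 3 ionises to a para-methoxy-stabilised benzylic cation that is trapped by the primary hydroxyl, and because no alkoxide is formed the lactone does not translactonise; the weak acid leaves the benzylic lactone C–O bond alone.

Step 8
Reactants: 12 (4S,5R)-5-[3-(benzyloxy)-4-methoxyphenyl]-4-({[3-(benzyloxy)-4-methoxyphenyl]methoxy}methyl)oxolan-2-one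
Product: 14 (4S,5R)-5-[3-(benzyloxy)-4-methoxyphenyl]-4-({[3-(benzyloxy)-4-methoxyphenyl]methoxy}methyl)-3-diazooxolan-2-one, via 3-trifluoroacetyl lactone 13 (not isolated)
Conditions: LiN(SiMe3)2, THF, −78 °C; CF3CO2CH2CF3; aq. NH4Cl; then MsN3, Et3N, H2O (1 equiv), MeCN, rt
Reagents that add atoms: methanesulfonyl azide, CS(=O)(=O)N=[N+]=[N-]
Why: Detrifluoroacetylative diazo transfer (deacylative Regitz-type reaction): Claisen acylation of the lithium enolate with the trifluoroacetate activates C3 as the 1,3-dicarbonyl compound 13, mesyl azide transfers N2 to C3 and the trifluoroacetyl group leaves on the sulfonamide nitrogen, while C4 and C5 are not touched.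

Step 9
Reactants: 14 (4S,5R)-5-[3-(benzyloxy)-4-methoxyphenyl]-4-({[3-(benzyloxy)-4-methoxyphenyl]methoxy}methyl)-3-diazooxolan-2-one
Product: 15 (1R,2S,5S,6R)-2,6-bis[3-(benzyloxy)-4-methoxyphenyl]-3,7-dioxabicyclo[3.3.0]octan-8-one (2-endo,6-exo furofuranone)
Conditions: Rh2(OAc)4 (2 mol %), CH2Cl2, rt, slow addition of 14 at high dilution
Reagents that add atoms: none
Why: Rh2(OAc)4 (divalent rhodium) takes N2 out of 14 and leaves an electrophilic rhodium-bound carbene at C3, which inserts through a concerted, three-centre, hydride-transfer-like transition state into the C2–H bond that is benzylic, α to O1 and activated by the para-methoxy group. The closest known reaction type is the dirhodium-catalysed 1,5 C–H insertion of α-diazo-γ-butyrolactones into the benzylic C–H bond of an arylmethyl ether, which gives furofuranones with the new aryl group endo. The oxolane closes by joining the carbene carbon to the fifth atom of the chain C3–C4–C5–O1–C2 (1,5-insertion, a five-membered ring on a five-membered ring), and since two fused five-membered rings can only be cis-fused, C3 is dictated by C4. At C2 the aryl group should come out endo, cis to the lactone carbonyl carbon, because the hydrogen that is transferred must point at the carbene while the aryl group sits pseudo-equatorial on the forming ring and away from the acetate ligands of the dirhodium core; C2 is thus relayed from C4 as well. The step needs 1,5-insertion to outrun 1,2-hydride shift from C4, attack on the arenes and ylide formation at O1, and it needs endo delivery at C2; the ring-held acceptor carbene, the electron-rich benzylic ether C–H bond, the acetate ligand set and slow addition at high dilution should secure the first, and any C2 epimer, which would end in the enantiomeric series after step 11, is removed here by chromatography or crystallisation.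

Step 10
Reactants: 15 (1R,2S,5S,6R)-2,6-bis[3-(benzyloxy)-4-methoxyphenyl]-3,7-dioxabicyclo[3.3.0]octan-8-one
Product: 16 (R)-[3-(benzyloxy)-4-methoxyphenyl]{(3S,4S,5S)-5-[3-(benzyloxy)-4-methoxyphenyl]-4-(hydroxymethyl)oxolan-3-yl}methanol (all-cis diol)
Conditions: LiAlH4, THF, 0 °C; Fieser work-up
Reagents that add atoms: none
Why: Hydride reduction of the lactone to the diol: LiAlH4 delivers the acyl carbon as CH2OH on C3 and frees the benzylic carbinol on C4 without touching any stereocentre, the benzyl ethers or the oxolane.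

Step 11
Reactants: 16 (R)-[3-(benzyloxy)-4-methoxyphenyl]{(3S,4S,5S)-5-[3-(benzyloxy)-4-methoxyphenyl]-4-(hydroxymethyl)oxolan-3-yl}methanol
Product: 18 (2S,3S,4S)-2-[3-(benzyloxy)-4-methoxyphenyl]-4-[3-(benzyloxy)-4-methoxybenzoyl]oxolane-3-carbaldehyde (all-trans), via all-cis keto aldehyde 17 (not isolated)
Conditions: (COCl)2, DMSO, CH2Cl2, −78 °C; Et3N, −78 → 0 °C; then DBU (0.2 equiv), 0 °C → rt
Reagents that add atoms: none
Why: Swern oxidation followed by base-mediated epimerisation: both hydroxyls are converted into alkoxysulfonium ions before Et3N is added, so the keto aldehyde forms without passing through a lactol that could be oxidised back to the lactone, and DBU then equilibrates the strained all-cis 17 through the enolate of the aldehyde (C3, with C4 also free to equilibrate through the ketone enolate) to the all-trans isomer, in which the C3 substituent is trans to both neighbours while the non-enolisable C2 anchors the configuration.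

Step 12
Reactants: 18 (2S,3S,4S)-2-[3-(benzyloxy)-4-methoxyphenyl]-4-[3-(benzyloxy)-4-methoxybenzoyl]oxolane-3-carbaldehyde
Product: 19 [(3S,4R,5S)-5-[3-(benzyloxy)-4-methoxyphenyl]-4-(hydroxymethyl)oxolan-3-yl][3-(benzyloxy)-4-methoxyphenyl]methanone
Conditions: NaBH4 (0.5 equiv), EtOH/CH2Cl2, −78 °C
Reagents that add atoms: none
Why: Chemoselective borohydride reduction: at −78 °C NaBH4 reduces the aldehyde far faster than the electron-rich, conjugated aryl ketone, and the conditions are too mild and short to enolise C4.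

Step 13
Reactants: 19 [(3S,4R,5S)-5-[3-(benzyloxy)-4-methoxyphenyl]-4-(hydroxymethyl)oxolan-3-yl][3-(benzyloxy)-4-methoxyphenyl]methanone
Product: 20 [(3S,4R,5S)-5-(3-hydroxy-4-methoxyphenyl)-4-(hydroxymethyl)oxolan-3-yl](3-hydroxy-4-methoxyphenyl)methanone (CNP0234761.1)
Conditions: H2 (1 atm), Pd/C (10 wt %), EtOAc, rt
Reagents that add atoms: none
Why: Catalytic hydrogenolysis of the two aryl benzyl ethers: ArO–CH2Ph bonds are cleaved on palladium much faster than the conjugated aryl ketone is reduced or the cyclic benzylic C2–O1 bond is cut in neutral ethyl acetate at 1 atm, so the reaction is stopped after uptake of two equivalents of H2.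

Compound list
1 | 3-(benzyloxy)-4-methoxybenzaldehyde | O=Cc1ccc(OC)c(OCc2ccccc2)c1 | starting material
2 | [3-(benzyloxy)-4-methoxyphenyl]methanol | OCc1ccc(OC)c(OCc2ccccc2)c1 | intermediate
3 | 3-(benzyloxy)-4-methoxybenzyl 2,2,2-trichloroacetimidate | N=C(OCc1ccc(OC)c(OCc2ccccc2)c1)C(Cl)(Cl)Cl | intermediate
4 | (R)-4-benzyloxazolidin-2-one | O=C1N[C@H](Cc2ccccc2)CO1 | starting material
5 | methyl 4-chloro-4-oxobutanoate | COC(=O)CCC(Cl)=O | starting material
6 | methyl 4-[(R)-4-benzyl-2-oxooxazolidin-3-yl]-4-oxobutanoate | COC(=O)CCC(=O)N1[C@H](Cc2ccccc2)COC1=O | intermediate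
7 | methyl (3R,4R)-3-{[(R)-4-benzyl-2-oxooxazolidin-3-yl]carbonyl}-4-[3-(benzyloxy)-4-methoxyphenyl]-4-hydroxybutanoate (syn-aldol hydroxy ester, not isolated) | COC(=O)C[C@@H](C(=O)N1[C@H](Cc2ccccc2)COC1=O)[C@@H](O)c1ccc(OC)c(OCc2ccccc2)c1 | intermediate
8 | (R)-4-benzyl-3-{[(2R,3R)-2-[3-(benzyloxy)-4-methoxyphenyl]-5-oxooxolan-3-yl]carbonyl}oxazolidin-2-one | O=C1O[C@@H](c2ccc(OC)c(OCc3ccccc3)c2)[C@H](C(=O)N2[C@H](Cc3ccccc3)COC2=O)C1 | intermediate
9 | (2R,3R)-2-[3-(benzyloxy)-4-methoxyphenyl]-5-oxooxolane-3-carboperoxoic acid (peroxy acid, not isolated) | O=C1O[C@@H](c2ccc(OC)c(OCc3ccccc3)c2)[C@H](C(=O)OO)C1 | intermediate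
10 | (2R,3R)-2-[3-(benzyloxy)-4-methoxyphenyl]-5-oxooxolane-3-carboxylic acid | O=C1O[C@@H](c2ccc(OC)c(OCc3ccccc3)c2)[C@H](C(=O)O)C1 | intermediate
11 | (4S,5R)-5-[3-(benzyloxy)-4-methoxyphenyl]-4-(hydroxymethyl)oxolan-2-one | O=C1O[C@@H](c2ccc(OC)c(OCc3ccccc3)c2)[C@H](CO)C1 | intermediate
12 | (4S,5R)-5-[3-(benzyloxy)-4-methoxyphenyl]-4-({[3-(benzyloxy)-4-methoxyphenyl]methoxy}methyl)oxolan-2-one | O=C1O[C@@H](c2ccc(OC)c(OCc3ccccc3)c2)[C@H](COCc2ccc(OC)c(OCc3ccccc3)c2)C1 | intermediate
13 | (4S,5R)-5-[3-(benzyloxy)-4-methoxyphenyl]-4-({[3-(benzyloxy)-4-methoxyphenyl]methoxy}methyl)-3-(trifluoroacetyl)oxolan-2-one (C3 enolisable and unassigned, not isolated) | O=C1O[C@@H](c2ccc(OC)c(OCc3ccccc3)c2)[C@H](COCc2ccc(OC)c(OCc3ccccc3)c2)C1C(=O)C(F)(F)F | intermediate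
14 | (4S,5R)-5-[3-(benzyloxy)-4-methoxyphenyl]-4-({[3-(benzyloxy)-4-methoxyphenyl]methoxy}methyl)-3-diazooxolan-2-one | O=C1O[C@@H](c2ccc(OC)c(OCc3ccccc3)c2)[C@H](COCc2ccc(OC)c(OCc3ccccc3)c2)C1=[N+]=[N-] | intermediate
15 | (1R,2S,5S,6R)-2,6-bis[3-(benzyloxy)-4-methoxyphenyl]-3,7-dioxabicyclo[3.3.0]octan-8-one (2-endo,6-exo) | O1[C@H](c2ccc(OC)c(OCc3ccccc3)c2)[C@@H]2C(=O)O[C@@H](c3ccc(OC)c(OCc4ccccc4)c3)[C@@H]2C1 | intermediate
16 | (R)-[3-(benzyloxy)-4-methoxyphenyl]{(3S,4S,5S)-5-[3-(benzyloxy)-4-methoxyphenyl]-4-(hydroxymethyl)oxolan-3-yl}methanol (all-cis) | O1[C@H](c2ccc(OC)c(OCc3ccccc3)c2)[C@H](CO)[C@H]([C@@H](O)c2ccc(OC)c(OCc3ccccc3)c2)C1 | intermediate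
17 | (2S,3R,4S)-2-[3-(benzyloxy)-4-methoxyphenyl]-4-[3-(benzyloxy)-4-methoxybenzoyl]oxolane-3-carbaldehyde (all-cis, not isolated) | O1[C@H](c2ccc(OC)c(OCc3ccccc3)c2)[C@H](C=O)[C@H](C(=O)c2ccc(OC)c(OCc3ccccc3)c2)C1 | intermediate
18 | (2S,3S,4S)-2-[3-(benzyloxy)-4-methoxyphenyl]-4-[3-(benzyloxy)-4-methoxybenzoyl]oxolane-3-carbaldehyde (all-trans) | O1[C@H](c2ccc(OC)c(OCc3ccccc3)c2)[C@@H](C=O)[C@H](C(=O)c2ccc(OC)c(OCc3ccccc3)c2)C1 | intermediate
19 | [(3S,4R,5S)-5-[3-(benzyloxy)-4-methoxyphenyl]-4-(hydroxymethyl)oxolan-3-yl][3-(benzyloxy)-4-methoxyphenyl]methanone | O1[C@H](c2ccc(OC)c(OCc3ccccc3)c2)[C@@H](CO)[C@H](C(=O)c2ccc(OC)c(OCc3ccccc3)c2)C1 | intermediate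
20 | [(3S,4R,5S)-5-(3-hydroxy-4-methoxyphenyl)-4-(hydroxymethyl)oxolan-3-yl](3-hydroxy-4-methoxyphenyl)methanone | COc1ccc(C(=O)[C@@H]2CO[C@H](c3ccc(OC)c(O)c3)[C@H]2CO)cc1O | target

Total step count: 13
Longest linear sequence: 11 steps (steps 3 to 13, from 4 and 5); the imidate branch (steps 1 and 2) joins at step 7.

Steps most likely to fail

Step 9. The carbene may be diverted (1,2-hydride migration from C4 to a butenolide, addition to an arene), or endo delivery at C2 may be incomplete, which lowers the enantiomeric purity downstream. The fallback forms the same C2–C3 bond by anionic acylation and sets C2 by hydride delivery; it sets out from 11 and comes back at 15. Alcohol 11 is esterified with commercial 3-(benzyloxy)-4-methoxybenzoic acid (DCC, DMAP, CH2Cl2) to the benzoate ester F1. LiN(SiMe3)2 (2.2 equiv, THF, −78 → 0 °C) generates the lactone enolate, which attacks the tethered ester carbonyl in a 5-exo-trig Claisen-type O→C acyl transfer and gives, after quench, the bicyclic hemiketal F2 (in equilibrium with the open 3-aroyl lactone; only the cis-fused form can close). Et3SiH with BF3·OEt2 (CH2Cl2, −78 °C) ionises the hemiketal and reduces the aryl-stabilised oxocarbenium ion from the convex face, which should place the aryl group endo and give 15.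

Step 11. The 1,4-keto aldehyde may be lost by β-elimination of O1 from an enolate (ring opening to an enal or enone) or by cyclodehydration, or the equilibration may stop short of the all-trans isomer. The fallback inverts C3 at the ester level and avoids the keto aldehyde; it sets out from 15 and comes back at 19. NaOMe in MeOH (rt) opens the lactone; the open hydroxy ester epimerises at C3 and the trans ester can no longer relactonise, so the all-trans hydroxy ester F3 should accumulate. LiAlH4 (THF, 0 °C) then gives the all-trans diol F4, and MnO2 (CH2Cl2, rt) oxidises only the benzylic carbinol to give 19, which also bypasses step 12.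

Step 7. The electron-rich imidate 3 may rearrange to the N-benzyl trichloroacetamide or alkylate itself faster than it alkylates the β-branched primary alcohol, or the acid may trigger translactonisation of 11. The fallback is a reductive etherification in which the ether carbon comes from the aldehyde; it sets out from 11 and comes back at 12. Alcohol 11 is silylated (TMSCl, Et3N, CH2Cl2) to the trimethylsilyl ether F5, which is combined with aldehyde 1 and Et3SiH under catalytic TMSOTf (CH2Cl2, −78 °C); the oxocarbenium ion formed from the aldehyde and the silyl ether is reduced in situ to 12, and steps 1 and 2 are then not needed.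

Further compounds
F1 | step 9 | [(2R,3S)-2-[3-(benzyloxy)-4-methoxyphenyl]-5-oxooxolan-3-yl]methyl 3-(benzyloxy)-4-methoxybenzoate | O=C1O[C@@H](c2ccc(OC)c(OCc3ccccc3)c2)[C@H](COC(=O)c2ccc(OC)c(OCc3ccccc3)c2)C1
F2 | step 9 | (1R,5S,6R)-2,6-bis[3-(benzyloxy)-4-methoxyphenyl]-2-hydroxy-3,7-dioxabicyclo[3.3.0]octan-8-one (hemiketal, C2 unassigned, in equilibrium with the open 3-aroyl lactone) | O1C(O)(c2ccc(OC)c(OCc3ccccc3)c2)[C@@H]2C(=O)O[C@@H](c3ccc(OC)c(OCc4ccccc4)c3)[C@@H]2C1
F3 | step 11 | methyl (2S,3S,4S)-2-[3-(benzyloxy)-4-methoxyphenyl]-4-{(R)-[3-(benzyloxy)-4-methoxyphenyl](hydroxy)methyl}oxolane-3-carboxylate | O1[C@H](c2ccc(OC)c(OCc3ccccc3)c2)[C@@H](C(=O)OC)[C@H]([C@@H](O)c2ccc(OC)c(OCc3ccccc3)c2)C1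
F4 | step 11 | (R)-[3-(benzyloxy)-4-methoxyphenyl]{(3S,4R,5S)-5-[3-(benzyloxy)-4-methoxyphenyl]-4-(hydroxymethyl)oxolan-3-yl}methanol (all-trans) | O1[C@H](c2ccc(OC)c(OCc3ccccc3)c2)[C@@H](CO)[C@H]([C@@H](O)c2ccc(OC)c(OCc3ccccc3)c2)C1
F5 | step 7 | (4S,5R)-5-[3-(benzyloxy)-4-methoxyphenyl]-4-{[(trimethylsilyl)oxy]methyl}oxolan-2-one | O=C1O[C@@H](c2ccc(OC)c(OCc3ccccc3)c2)[C@H](CO[Si](C)(C)C)C1
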